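**Retrosynthetic overview**

1. Target ⇐ 12‑hydroxyquinone (acetylation) ⇐ 12,13‑epoxyquinone ⇐ 12‑deoxy quinone; the C12 oxygen goes in last.
2. Ring B (closed last): C7–C8 by acid cyclodehydration of a C5–CH2CHO side chain onto the hydroquinone, then oxidation to the quinone.
3. Key disconnection, C9–C10 together with O–C20: the radical cation of a 3‑methylidenecyclohexanecarboxylic acid is captured by its own CO2H, and the resulting bridgehead lactone radical adds to 2‑isopropylbenzoquinone (ring C, from benzoquinone and isobutyric acid).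
4. Ring A acid from cyclohexenone: asymmetric conjugate vinylation/enolate alkylation, vinyl → CO2H, methylenation, C4 methylation.
5. Ring order: A and C start as six‑membered rings → lactone ring (key step) → B.

Assumption: positions are quoted in abietane numbering (C19 = lactone C=O, C20 = lactone CH2); α/β mean below/above the plane in the usual drawing.

**Step 1**
Reactants: 1 cyclohex‑2‑en‑1‑one; 2 2,2‑dimethoxyethan‑1‑ol
Product: 5 (2S,3S)-2-(2,2-dimethoxyethyl)-3-ethenylcyclohexan-1-one, via 2,2-dimethoxyethyl triflate 3 (not isolated), via bromomagnesium enolate 4 (not isolated)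
Conditions: 2, Tf2O, 2,6‑lutidine, CH2Cl2, −78 °C (cold silica plug gives 3); 1, CH2=CHMgBr, CuBr·SMe2 (5 mol %), Josiphos‑type ligand (6 mol %, enantiomer giving 3S), t‑BuOMe, −78 °C; then 3, DMPU, −78 → 0 °C
Reagents that add atoms: vinylmagnesium bromide, C=C[Mg]Br
Why: Cu‑catalysed asymmetric conjugate addition of a Grignard reagent with in‑situ enolate alkylation; the catalyst sets C4 (S) and the primary triflate enters C5 anti to the vinyl group (trans), any cis epimer at the enolisable C5 being equilibrated by the K2CO3 of step 2.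

**Step 2**
Reactants: 5
Product: 6 (1R,2S)-2-(2,2-dimethoxyethyl)-3-oxocyclohexane-1-carboxylic acid
Conditions: KMnO4 (5 mol %), NaIO4, K2CO3, t‑BuOH/H2O, 20 °C; pH 4–5 work‑up
Reagents that add atoms: sodium periodate, [Na+].[O-]I(=O)(=O)=O; water, O
Why: Lemieux–von Rudloff cleavage turns the vinyl group into CO2H at pH 8, where ketone and acetal survive; C4 is configurationally stable and C5 settles trans (diequatorial) to it.

**Step 3**
Reactants: 6 (trans isomer)
Product: 7 (1R,2S)-2-(2,2-dimethoxyethyl)-3-methylidenecyclohexane-1-carboxylic acid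
Conditions: Zn, CH2Br2, TiCl4 (Lombardo reagent, excess), THF/CH2Cl2, 0 → 20 °C
Reagents that add atoms: dibromomethane, BrCBr
Why: Lombardo methylenation is non‑basic and tolerates free acids, so the ketone becomes the exocyclic alkene without epimerising C5, which is now fixed and carries the absolute configuration onward.

**Step 4**
Reactants: 7
Product: 9 (1S,2R)-2-(2,2-dimethoxyethyl)-1-methyl-3-methylidenecyclohexane-1-carboxylic acid, via dilithium enediolate 8 (not isolated)
Conditions: LDA (2.3 equiv), THF, −78 → 0 °C; MeI, −78 → 20 °C; pH 5 phosphate work‑up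
Reagents that add atoms: iodomethane, CI
Why: carboxylic acid dianion alkylation; A(1,3) strain puts the C5 side chain axial, so MeI attacks the exocyclic enediolate from the opposite (α) face and C4 is set with CO2H cis to the side chain.

**Step 5**
Reactants: 10 1,4‑benzoquinone; 11 2‑methylpropanoic acid
Product: 12 2-(propan-2-yl)cyclohexa-2,5-diene-1,4-dione
Conditions: AgNO3 (20 mol %), (NH4)2S2O8, MeCN/H2O, 65 °C; 10 in excess
Reagents that add atoms: none
Why: Jacobsen–Torssell radical alkylation: Ag(II) decarboxylates the acid and the isopropyl radical adds to the quinone, which persulfate re‑oxidises.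

**Step 6 (key step)**
Reactants: 9; 12
Product: 14 (1S,5R,9R)-5-[2,5-dihydroxy-4-(propan-2-yl)phenyl]-9-(2,2-dimethoxyethyl)-1-methyl-3-oxabicyclo[3.3.1]nonan-2-one, via bridgehead lactone radical 13 (not isolated)
Conditions: 3,6‑di‑tert‑butyl‑9‑mesityl‑10‑phenylacridinium BF4 (5 mol %), 12 (1.1 equiv), DCE/TFE 9:1, 450 nm LEDs, 20 °C, Ar
Reagents that add atoms: none
Why: Proposed new method: the excited acridinium (E* ≈ +2.1 V) oxidises the 1,1‑disubstituted alkene of 9 to its radical cation, the cis‑1,3 CO2H adds to the CH2 terminus (anti‑Markovnikov, 6‑endo) to close the lactone and leave tertiary bridgehead radical 13, which cannot invert and adds (Giese type) to the free position of 12 para to the isopropyl group, the adduct radical being reduced by the acridinyl radical and tautomerising to 14, so C10 (R) is set solely by the C4 carboxyl delivering C20 on the β face with the aryl group exo; the closest known reactions are acridinium‑photoredox anti‑Markovnikov hydrolactonisation of alkenoic acids, photo‑NOCAS nucleophile–olefin–arene couplings and Jacobsen–Torssell alkylation of quinones by tertiary and bridgehead radicals; the 2,6‑regioisomer, which may form in comparable amount, is removed by chromatography.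

**Step 7**
Reactants: 14
Product: 16 (4S,5R,10R)-11,14-dioxoabieta-6,8,12-trien-19,20-olide, via hydroquinone 15 (not isolated)
Conditions: TsOH·H2O (20 mol %), acetone/H2O 20:1, 45 °C; then Ag2O, MgSO4, Et2O, 20 °C
Reagents that add atoms: none
Why: acetal hydrolysis, intramolecular Friedel–Crafts hydroxyalkylation at C8 (ortho to OH, the only position within reach) and dehydration give the C6=C7 styrene (cyclodehydration), and Ag2O then oxidises the hydroquinone to the quinone; no stereocentre is touched.

**Step 8**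
Reactants: 16
Product: 17 (4S,5R,10R)-12,13-epoxy-11,14-dioxoabieta-6,8-dien-19,20-olide (both epoxide faces)
Conditions: 30 % H2O2, Na2CO3 (cat.), THF/H2O, 0 °C
Reagents that add atoms: hydrogen peroxide, OO
Why: Weitz–Scheffer nucleophilic epoxidation; HOO− attacks C12, the only unsubstituted quinone carbon, while the tetrasubstituted C8=C9 and the lactone are untouched at 0 °C, and the epoxide face is irrelevant because both centres become sp2 in step 9.

**Step 9**
Reactants: 17
Product: 19 (4S,5R,10R)-12-acetoxy-11,14-dioxoabieta-6,8,12-trien-19,20-olide (CNP0596241.1), via hydroxyquinone 18 (not isolated)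
Conditions: DBU (1.05 equiv), CH2Cl2, −20 °C; then Ac2O, DMAP (cat.), 0 °C
Reagents that add atoms: acetic anhydride, CC(=O)OC(C)=O
Why: base‑induced E1cB opening of the α,β‑epoxy ketone (loss of H12, cleavage of C13–O) gives the 12‑hydroxyquinone anion, which is O‑acetylated in the same flask; short exposure at low temperature avoids epimerising the vinylogous C5–H.

**Compound list**

1 | cyclohex-2-en-1-one | O=C1C=CCCC1 | starting material
2 | 2,2-dimethoxyethan-1-ol | COC(CO)OC | starting material
3 | 2,2-dimethoxyethyl trifluoromethanesulfonate | COC(COS(=O)(=O)C(F)(F)F)OC | intermediate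
4 | bromomagnesium (3S)-3-ethenylcyclohex-1-en-1-olate | C=C[C@@H]1CCCC(O[Mg]Br)=C1 | intermediate
5 | (2S,3S)-2-(2,2-dimethoxyethyl)-3-ethenylcyclohexan-1-one | O=C1CCC[C@@H](C=C)[C@@H]1CC(OC)OC | intermediate
6 | (1R,2S)-2-(2,2-dimethoxyethyl)-3-oxocyclohexane-1-carboxylic acid | O=C1CCC[C@@H](C(=O)O)[C@@H]1CC(OC)OC | intermediate
7 | (1R,2S)-2-(2,2-dimethoxyethyl)-3-methylidenecyclohexane-1-carboxylic acid | C=C1CCC[C@@H](C(=O)O)[C@@H]1CC(OC)OC | intermediate
8 | dilithium enediolate of 7 (C2 configuration unchanged) | C=C1CCCC(=C(O[Li])O[Li])[C@@H]1CC(OC)OC | intermediate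
9 | (1S,2R)-2-(2,2-dimethoxyethyl)-1-methyl-3-methylidenecyclohexane-1-carboxylic acid | C=C1CCC[C@](C)(C(=O)O)[C@@H]1CC(OC)OC | intermediate
10 | 1,4-benzoquinone | O=C1C=CC(=O)C=C1 | starting material
11 | 2-methylpropanoic acid | CC(C)C(=O)O | starting material
12 | 2-(propan-2-yl)cyclohexa-2,5-diene-1,4-dione | CC(C)C1=CC(=O)C=CC1=O | intermediate
13 | (1S,9R)-9-(2,2-dimethoxyethyl)-1-methyl-2-oxo-3-oxabicyclo[3.3.1]nonan-5-yl radical | [C]12CCC[C@](C)(C(=O)OC1)[C@@H]2CC(OC)OC | intermediate
14 | (1S,5R,9R)-5-[2,5-dihydroxy-4-(propan-2-yl)phenyl]-9-(2,2-dimethoxyethyl)-1-methyl-3-oxabicyclo[3.3.1]nonan-2-one | CC(C)c1cc(O)c(cc1O)[C@]12CCC[C@](C)(C(=O)OC1)[C@@H]2CC(OC)OC | intermediate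
15 | (4S,5R,10R)-11,14-dihydroxyabieta-6,8,11,13-tetraen-19,20-olide | Oc1cc(C(C)C)c(O)c2c1[C@]34CCC[C@](C)(C(=O)OC3)[C@@H]4C=C2 | intermediate
16 | (4S,5R,10R)-11,14-dioxoabieta-6,8,12-trien-19,20-olide | O=C1C=C(C(C)C)C(=O)C2=C1[C@]34CCC[C@](C)(C(=O)OC3)[C@@H]4C=C2 | intermediate
17 | (4S,5R,10R)-12,13-epoxy-11,14-dioxoabieta-6,8-dien-19,20-olide (C12/C13: both faces) | O=C1C5OC5(C(C)C)C(=O)C2=C1[C@]34CCC[C@](C)(C(=O)OC3)[C@@H]4C=C2 | intermediate
18 | (4S,5R,10R)-12-hydroxy-11,14-dioxoabieta-6,8,12-trien-19,20-olide | OC1=C(C(C)C)C(=O)C2=C(C1=O)[C@]34CCC[C@](C)(C(=O)OC3)[C@@H]4C=C2 | intermediate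
19 | (4S,5R,10R)-12-acetoxy-11,14-dioxoabieta-6,8,12-trien-19,20-olide | CC(=O)OC1=C(C(C)C)C(=O)C2=C(C1=O)[C@]13CCC[C@](C)(C(=O)OC1)[C@@H]3C=C2 | target

**Step count**

Total steps: 9. Longest linear sequence: 8 (steps 1–4 and 6–9; step 5 runs in parallel).

**Three steps most likely to fail**

Step 6. The alkene (about +2.3 to +2.5 V) lies at the limit of the photocatalyst, the hydroquinone product can quench the excited catalyst, and addition to 12 may give the 2,6‑isomer in comparable amount. The fallback sets out from 9 and comes back at 14; it separates lactonisation from radical generation and leaves the quinone regiochemistry as it is. The sodium salt of 9 is epoxidised with dimethyldioxirane (acetone, 0 °C) on the α face, the β face being shielded by the axial C5 side chain, to give (3S,4S,5S)-4-(2,2-dimethoxyethyl)-5-methyl-1-oxaspiro[2.5]octane-5-carboxylic acid F1. On warming in DMF (60 °C) its carboxylate opens the epoxide at CH2 to the bridgehead alcohol (1S,5S,9S)-9-(2,2-dimethoxyethyl)-5-hydroxy-1-methyl-3-oxabicyclo[3.3.1]nonan-2-one F2. Methyl chlorooxoacetate/Et3N/DMAP converts it into the methyl oxalate F3, and CsOH (1 equiv, THF/H2O) into the caesium oxalate F4. Ir[dF(CF3)ppy]2(dtbbpy)PF6 (1 mol %), 12, DME/DMF/H2O and blue LEDs then release radical 13 by double decarboxylation, and its addition to 12 gives 14.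

Step 1. The enantioselectivity of the vinyl Grignard addition and C‑ versus O‑alkylation of the magnesium enolate by the β,β‑dialkoxy triflate are both uncertain. The fallback sets out from 1 and comes back at 5; it addresses the alkylation, not the enantioselectivity. The same Cu‑catalysed vinylation is quenched with TMSCl to isolate {[(3S)-3-ethenylcyclohex-1-en-1-yl]oxy}trimethylsilane F5. Mukaiyama–Michael addition to nitroethylene (SnCl4, CH2Cl2, −78 °C) gives (2S,3S)-3-ethenyl-2-(2-nitroethyl)cyclohexan-1-one F6. A Nef reaction run in methanol (NaOMe, then H2SO4/MeOH, −40 °C) delivers the dimethyl acetal 5.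

Step 9. Base may epimerise C5 or attack the dienone before the epoxide opens, and the epoxide of step 8 may itself be hard to obtain cleanly. The fallback sets out from 16 and comes back at 18, bypassing the epoxide. Oxidative amination of 16 with morpholine (EtOH, air, 20 °C) at C12 gives (4S,5R,10R)-12-(morpholin-4-yl)-11,14-dioxoabieta-6,8,12-trien-19,20-olide F7. Hydrolysis of this vinylogous amide (2 M HCl, dioxane, 60 °C) gives 18, which is acetylated (Ac2O, pyridine) to 19.

**Further compounds**

F1 | step 6 | (3S,4S,5S)-4-(2,2-dimethoxyethyl)-5-methyl-1-oxaspiro[2.5]octane-5-carboxylic acid | C1O[C@]12CCC[C@](C)(C(=O)O)[C@@H]2CC(OC)OC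
F2 | step 6 | (1S,5S,9S)-9-(2,2-dimethoxyethyl)-5-hydroxy-1-methyl-3-oxabicyclo[3.3.1]nonan-2-one | O[C@]12CCC[C@](C)(C(=O)OC1)[C@@H]2CC(OC)OC
F3 | step 6 | methyl oxalate of F2 | COC(=O)C(=O)O[C@]12CCC[C@](C)(C(=O)OC1)[C@@H]2CC(OC)OC
F4 | step 6 | caesium oxalate of F2 | [Cs+].[O-]C(=O)C(=O)O[C@]12CCC[C@](C)(C(=O)OC1)[C@@H]2CC(OC)OC
F5 | step 1 | {[(3S)-3-ethenylcyclohex-1-en-1-yl]oxy}trimethylsilane | C=C[C@@H]1CCCC(O[Si](C)(C)C)=C1
F6 | step 1 | (2S,3S)-3-ethenyl-2-(2-nitroethyl)cyclohexan-1-one | O=C1CCC[C@@H](C=C)[C@@H]1CC[N+](=O)[O-]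
F7 | step 9 | (4S,5R,10R)-12-(morpholin-4-yl)-11,14-dioxoabieta-6,8,12-trien-19,20-olide | O=C1C(N5CCOCC5)=C(C(C)C)C(=O)C2=C1[C@]34CCC[C@](C)(C(=O)OC3)[C@@H]4C=C2
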